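**Plan**
1. Retrosynthesis: the oxane is cut at C2–C3. O1–C2(OH)(CH3) is read as the tetrahedral adduct of a primary acetate, and C3(H)(Br) as a carbenoid carbon, so the ring opens to the acyclic acetate/geminal dibromide 12.
2. Further cuts: CHBr2 from CHO; the acetate and aldehyde arms from a γ-butyrolactone; CH=CHBr from an aldehyde; C–Cl from an epoxide; the bond from ring carbon C5 to the side chain from a conjugate addition to furan-2(5H)-one.
3. Forward: alkenylboronate plus butenolide gives the lactone carrying C5; epoxidation, chloride opening, glycol cleavage and bromo-olefination build the side chain; the lactone is opened to acetate plus aldehyde, then CHBr2; the oxane ring is closed last.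
4. Stereochemistry: C5 from the (S)-BINAP/Rh conjugate addition; the tertiary C–Cl centre from Sharpless epoxidation with D-(−)-diethyl tartrate and invertive chloride opening; the E-bromoalkene from Takai olefination; C3 from the chair transition state of the ring closure and C2 from anomeric equilibration.

Key step: step 11

Remark: (S)-BINAP is assumed to deliver the alkenyl group to the same butenolide face as in the cyclic enone series, which gives (4S)-4; if the sense proves opposite, (R)-BINAP is used.

**Step 1**
Reactants: 1 but-2-yn-1-ol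
Product: 2 (Z)-3-(4,4,5,5-tetramethyl-1,3,2-dioxaborolan-2-yl)but-2-en-1-ol
Conditions: B2pin2, CuCl (cat.), PCy3, NaOt-Bu (cat.), MeOH, toluene, rt
Reagents that add atoms: bis(pinacolato)diboron, CC1(C)OB(OC1(C)C)B1OC(C)(C)C(C)(C)O1
Why: CuCl/phosphine-catalysed borylcupration adds Cu–Bpin syn across the alkyne with boron at the carbon remote from the propargylic oxygen and MeOH protonates the C–Cu bond (formal hydroboration), which fixes H and B cis and so the later E geometry.

**Step 2**
Reactants: 2 (Z)-3-(4,4,5,5-tetramethyl-1,3,2-dioxaborolan-2-yl)but-2-en-1-ol; 3 furan-2(5H)-one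
Product: 4 (4S)-4-[(2E)-4-hydroxybut-2-en-2-yl]oxolan-2-one
Conditions: [Rh(OH)((S)-BINAP)]2 (cat.), 2 (2 equiv), dioxane/H2O 10:1, 40 °C
Reagents that add atoms: none
Why: Hayashi–Miyaura rhodium-catalysed asymmetric conjugate addition, in which B-to-Rh transmetalation with retention of alkene geometry and insertion of the butenolide into the alkenyl–Rh bond on the face left open by (S)-BINAP set the ring stereocentre as S, and water protonates the rhodium enolate.

**Step 3**
Reactants: 4 (4S)-4-[(2E)-4-hydroxybut-2-en-2-yl]oxolan-2-one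
Product: 5 (4R)-4-[(2R,3R)-3-(hydroxymethyl)-2-methyloxiran-2-yl]oxolan-2-one
Conditions: Ti(O-iPr)4 (cat.), D-(−)-diethyl tartrate (cat.), t-BuOOH, 4 Å MS, CH2Cl2, −20 °C
Reagents that add atoms: tert-butyl hydroperoxide, CC(C)(C)OO
Why: Sharpless asymmetric epoxidation under reagent control, D-(−)-diethyl tartrate giving the (2R,3R)-epoxy alcohol from an E-trisubstituted allylic alcohol (the mirror image of the geraniol/L-(+)-tartrate case), with syn-stereospecific oxygen transfer so that the alkene geometry becomes the trans relation of the lactone and CH2OH groups.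

**Step 4**
Reactants: 5 (4R)-4-[(2R,3R)-3-(hydroxymethyl)-2-methyloxiran-2-yl]oxolan-2-one
Product: 6 (4R)-4-[(2S,3R)-2-chloro-3,4-dihydroxybutan-2-yl]oxolan-2-one
Conditions: ClTi(O-iPr)3, CH2Cl2, 0 °C to rt; aqueous work-up
Reagents that add atoms: chlorotitanium triisopropoxide, CC(C)O[Ti](Cl)(OC(C)C)OC(C)C
Why: titanium-assisted opening of a 2,3-epoxy alcohol, in which chelation of the alkoxide and the epoxide oxygen to ClTi(O-iPr)3 activates the epoxide and chloride attacks the tertiary carbon, which best carries positive charge, from the back side, so the C–Cl centre is set as S by inversion.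

**Step 5**
Reactants: 6 (4R)-4-[(2S,3R)-2-chloro-3,4-dihydroxybutan-2-yl]oxolan-2-one
Product: 7 (2S)-2-chloro-2-[(3R)-5-oxooxolan-3-yl]propanal
Conditions: NaIO4, THF/H2O, 0 °C to rt
Reagents that add atoms: none
Why: Malaprade glycol cleavage releases the aldehyde and formaldehyde under neutral conditions, and the α-carbon is quaternary so the chloride centre can neither epimerise nor eliminate.

**Step 6**
Reactants: 7 (2S)-2-chloro-2-[(3R)-5-oxooxolan-3-yl]propanal
Product: 8 (4R)-4-[(2S,3E)-4-bromo-2-chlorobut-3-en-2-yl]oxolan-2-one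
Conditions: CHBr3, CrBr2, THF, 0 °C to rt
Reagents that add atoms: bromoform, BrC(Br)Br
Why: Takai olefination, in which the geminal dichromium species formed from CHBr3 and CrBr2 adds to the aldehyde and eliminates to the E-alkenyl bromide, the all-bromide medium avoiding halogen scrambling and the lactone being inert to divalent chromium.

**Step 7**
Reactants: 8 (4R)-4-[(2S,3E)-4-bromo-2-chlorobut-3-en-2-yl]oxolan-2-one
Product: 9 (3R,4S,5E)-6-bromo-4-chloro-3-(hydroxymethyl)-N-methoxy-N,4-dimethylhex-5-enamide
Conditions: MeNH(OMe)·HCl, i-PrMgCl (2 equiv per amine salt), THF, −20 °C; then 8, −20 to 0 °C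
Reagents that add atoms: N,O-dimethylhydroxylamine hydrochloride, CNOC.Cl
Why: aminolysis of the γ-lactone by the preformed magnesium amide of N,O-dimethylhydroxylamine (Weinreb amide formation) opens the ring at low temperature without free Grignard reagent, freeing the primary alcohol and leaving both stereocentres untouched.

**Step 8**
Reactants: 9 (3R,4S,5E)-6-bromo-4-chloro-3-(hydroxymethyl)-N-methoxy-N,4-dimethylhex-5-enamide
Product: 10 [(2R,3S,4E)-5-bromo-3-chloro-2-{2-[methoxy(methyl)amino]-2-oxoethyl}-3-methylpent-4-en-1-yl] acetate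
Conditions: Ac2O, pyridine, DMAP (cat.), CH2Cl2, 0 °C
Reagents that add atoms: acetic anhydride, CC(=O)OC(C)=O
Why: DMAP-catalysed acetylation of the primary alcohol installs the ester that becomes O1–C2 of the ring and blocks relactonisation of the γ-hydroxy amide.

**Step 9**
Reactants: 10 [(2R,3S,4E)-5-bromo-3-chloro-2-{2-[methoxy(methyl)amino]-2-oxoethyl}-3-methylpent-4-en-1-yl] acetate
Product: 11 [(2R,3S,4E)-5-bromo-3-chloro-3-methyl-2-(2-oxoethyl)pent-4-en-1-yl] acetate
Conditions: Cp2Zr(H)Cl (1.5 equiv), THF, rt, short reaction time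
Reagents that add atoms: none
Why: Cp2Zr(H)Cl reduces the tertiary amide through a stable zirconated hemiaminal that gives the aldehyde on work-up, a reduction known to leave esters untouched and expected to be much faster than hydrozirconation of a hindered 1,2-disubstituted bromoalkene.

**Step 10**
Reactants: 11 [(2R,3S,4E)-5-bromo-3-chloro-3-methyl-2-(2-oxoethyl)pent-4-en-1-yl] acetate
Product: 12 [(2R,3S,4E)-5-bromo-3-chloro-2-(2,2-dibromoethyl)-3-methylpent-4-en-1-yl] acetate
Conditions: P(OPh)3, Br2, Et3N, CH2Cl2, −78 °C to rt
Reagents that add atoms: bromine, BrBr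
Why: deoxygenative geminal dibromination of an aldehyde with the triphenyl phosphite–bromine adduct, in which the carbonyl oxygen is activated on phosphorus and replaced by two bromides, with no free Br2 left to add to the alkene and base present to trap acid.

**Step 11**
Reactants: 12 [(2R,3S,4E)-5-bromo-3-chloro-2-(2,2-dibromoethyl)-3-methylpent-4-en-1-yl] acetate
Product: 15 (2R,3S,5R)-3-bromo-5-[(2S,3E)-4-bromo-2-chlorobut-3-en-2-yl]-2-methyloxan-2-ol, via 1-bromoalkyllithium carbenoid 13 (not isolated), via lithium hemiketal alkoxide 14 (not isolated)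
Conditions: n-BuLi (1.0 equiv), THF/Et2O/pentane 4:1:1, −110 °C; AcOH, −110 °C to rt
Reagents that add atoms: none
Why: Proposed new method: Br/Li exchange at the geminal dibromide of 12 gives the configurationally labile 1-bromoalkyllithium carbenoid 13, whose carbanionic carbon adds to the neighbouring acetate carbonyl to give the lithium hemiketal alkoxide 14, which should be stable at −110 °C and is protonated cold to the hemiketal. The closest known reaction type is the intermolecular acylation of halomethyl- and dibromomethyllithium carbenoids by esters (Kowalski homologation, halomethyl ketone synthesis from esters), here made intramolecular in the manner of a Parham cyclisation. The oxane ring closes by 6-exo-trig attack of C3 on the ester carbon C2, the ring oxygen O1 being the alkoxy oxygen of the acetate. C3 is set under Curtin–Hammett control in a chair transition state that places Br equatorial and cis to the equatorial C5 side chain (3S), and C2 is set thermodynamically after protonation, because ring–chain tautomerism of the hemiketal lets OH settle axial (anomeric effect) with the methyl group equatorial (2R). The step needs exchange at CHBr2 in preference to the alkenyl bromide and the tertiary chloride, and addition to the ester in preference to attack of n-BuLi on it; this is secured by the far higher exchange rate of geminal dibromides at −110 °C, by one equivalent of n-BuLi and by the intramolecular trap. The cold acidic quench prevents collapse of 14 to the open bromo ketone alkoxide and its displacement of bromide.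

**Compound list**
1 | but-2-yn-1-ol | CC#CCO | starting material
2 | (Z)-3-(4,4,5,5-tetramethyl-1,3,2-dioxaborolan-2-yl)but-2-en-1-ol | OC/C=C(\C)B1OC(C)(C)C(C)(C)O1 | intermediate
3 | furan-2(5H)-one | O=C1OCC=C1 | starting material
4 | (4S)-4-[(2E)-4-hydroxybut-2-en-2-yl]oxolan-2-one | OC/C=C(\C)[C@@H]1CC(=O)OC1 | intermediate
5 | (4R)-4-[(2R,3R)-3-(hydroxymethyl)-2-methyloxiran-2-yl]oxolan-2-one | C[C@@]1(O[C@@H]1CO)[C@@H]2CC(=O)OC2 | intermediate
6 | (4R)-4-[(2S,3R)-2-chloro-3,4-dihydroxybutan-2-yl]oxolan-2-one | C[C@@](Cl)([C@H](O)CO)[C@@H]1CC(=O)OC1 | intermediate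
7 | (2S)-2-chloro-2-[(3R)-5-oxooxolan-3-yl]propanal | C[C@@](Cl)(C=O)[C@@H]1CC(=O)OC1 | intermediate
8 | (4R)-4-[(2S,3E)-4-bromo-2-chlorobut-3-en-2-yl]oxolan-2-one | C[C@@](Cl)(/C=C/Br)[C@@H]1CC(=O)OC1 | intermediate
9 | (3R,4S,5E)-6-bromo-4-chloro-3-(hydroxymethyl)-N-methoxy-N,4-dimethylhex-5-enamide | C[C@@](Cl)(/C=C/Br)[C@@H](CO)CC(=O)N(C)OC | intermediate
10 | [(2R,3S,4E)-5-bromo-3-chloro-2-{2-[methoxy(methyl)amino]-2-oxoethyl}-3-methylpent-4-en-1-yl] acetate | C[C@@](Cl)(/C=C/Br)[C@@H](COC(C)=O)CC(=O)N(C)OC | intermediate
11 | [(2R,3S,4E)-5-bromo-3-chloro-3-methyl-2-(2-oxoethyl)pent-4-en-1-yl] acetate | C[C@@](Cl)(/C=C/Br)[C@@H](COC(C)=O)CC=O | intermediate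
12 | [(2R,3S,4E)-5-bromo-3-chloro-2-(2,2-dibromoethyl)-3-methylpent-4-en-1-yl] acetate | C[C@@](Cl)(/C=C/Br)[C@@H](COC(C)=O)CC(Br)Br | intermediate
13 | [(2R,3S,4E)-5-bromo-2-(2-bromo-2-lithioethyl)-3-chloro-3-methylpent-4-en-1-yl] acetate (carbenoid, carbanion centre labile) | C[C@@](Cl)(/C=C/Br)[C@@H](COC(C)=O)CC(Br)[Li] | intermediate
14 | lithium (3S,5R)-3-bromo-5-[(2S,3E)-4-bromo-2-chlorobut-3-en-2-yl]-2-methyloxan-2-olate | C[C@@](Cl)(/C=C/Br)[C@H]1COC(C)(O[Li])[C@@H](Br)C1 | intermediate
15 | (2R,3S,5R)-3-bromo-5-[(2S,3E)-4-bromo-2-chlorobut-3-en-2-yl]-2-methyloxan-2-ol | C[C@@](Cl)(/C=C/Br)[C@H]1CO[C@@](C)(O)[C@@H](Br)C1 | target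

**Step count and risks**
Total steps: 11. Longest linear sequence: 11 steps (from but-2-yn-1-ol).

Steps most likely to fail:

1. Step 11. The ring closure may fail through competing Br/Li exchange at the alkenyl bromide, attack of n-BuLi on the acetate, proton transfer from the acetyl methyl group to the carbenoid, 1,2-hydride shift of the carbenoid, or poor facial control at C3. The fallback uses known chemistry and sets out from lactone 8. Reduction with i-Bu2AlH (CH2Cl2, −78 °C) should give the lactol (4R)-4-[(2S,3E)-4-bromo-2-chlorobut-3-en-2-yl]oxolan-2-ol F1. Wittig reaction of F1 with the ylide from (1-methoxyethyl)triphenylphosphonium chloride and KOt-Bu (THF, −40 to 0 °C, excess ylide because the lactol OH consumes one equivalent) should give the hydroxy enol ether (2R,3S,4E)-5-bromo-3-chloro-2-(3-methoxybut-2-en-1-yl)-3-methylpent-4-en-1-ol F2 as an E/Z mixture. NBS in THF/H2O at 0 °C, followed by dilute aqueous acid if a mixed methyl ketal persists, brominates the enol ether carbon and unmasks the methyl ketone, onto which the primary hydroxyl closes. This comes back to the route at 15, together with its C3 epimer, which is equilibrated toward the diequatorial isomer with a trace of HBr and separated.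

2. Step 6. Divalent chromium may reduce the tertiary α C–Cl bond of the aldehyde, or olefination of the neopentyl-type aldehyde may be too slow. The fallback sets out from aldehyde 7. Boron–Wittig olefination with CH2(Bpin)2 and lithium 2,2,6,6-tetramethylpiperidide (THF, −78 °C) should give the E-alkenylboronate (4R)-4-[(2R,3E)-2-chloro-4-(4,4,5,5-tetramethyl-1,3,2-dioxaborolan-2-yl)but-3-en-2-yl]oxolan-2-one F3; the descriptor at the chloride centre changes only because the CIP priorities change. Stereoretentive bromodeboronation with NBS in MeCN at rt comes back to the route at 8.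

3. Step 4. Chloride may attack the wrong epoxide carbon, the hindered tertiary centre may ionise with loss of configuration, or the lactone carbonyl may take part. The fallback sets out from allylic alcohol 4 and replaces epoxide opening by halonium chemistry. Titanium-catalysed enantioselective bromochlorination of the allylic alcohol (NBS, ClTi(O-iPr)3, chiral tridentate Schiff-base ligand, hexanes, −20 °C) places chloride anti at the tertiary carbon and bromide at the adjacent carbon, giving (4R)-4-[(2S,3R)-3-bromo-2-chloro-4-hydroxybutan-2-yl]oxolan-2-one F4. K2CO3 in acetone closes the terminal epoxide (4R)-4-{(1S)-1-chloro-1-[(2S)-oxiran-2-yl]ethyl}oxolan-2-one F5. H5IO6 in aqueous THF cleaves the epoxide and comes back to the route at 7.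

**Further compounds**
F1 | step 11 | (4R)-4-[(2S,3E)-4-bromo-2-chlorobut-3-en-2-yl]oxolan-2-ol | C[C@@](Cl)(/C=C/Br)[C@@H]1CC(O)OC1
F2 | step 11 | (2R,3S,4E)-5-bromo-3-chloro-2-(3-methoxybut-2-en-1-yl)-3-methylpent-4-en-1-ol | C[C@@](Cl)(/C=C/Br)[C@@H](CO)CC=C(C)OC
F3 | step 6 | (4R)-4-[(2R,3E)-2-chloro-4-(4,4,5,5-tetramethyl-1,3,2-dioxaborolan-2-yl)but-3-en-2-yl]oxolan-2-one | C[C@@](Cl)(/C=C/B1OC(C)(C)C(C)(C)O1)[C@@H]2CC(=O)OC2
F4 | step 4 | (4R)-4-[(2S,3R)-3-bromo-2-chloro-4-hydroxybutan-2-yl]oxolan-2-one | C[C@@](Cl)([C@H](Br)CO)[C@@H]1CC(=O)OC1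
F5 | step 4 | (4R)-4-{(1S)-1-chloro-1-[(2S)-oxiran-2-yl]ethyl}oxolan-2-one | C[C@@](Cl)([C@@H]1CO1)[C@@H]2CC(=O)OC2
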